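**Analysis of the target**

Compound 31 is a germacranolide: a ten-membered carbocycle C1–C10 with trisubstituted double bonds C1=C10 and C4=C5, and an α-methylene-γ-lactone (O on C6, carbonyl C12, C11=C13) fused across C6–C7. Both ring alkenes carry their ring bonds cis (C2 cis to C9, C3 cis to C6); they are E by the sequence rule only because C14 (CHO) and C15 (CH2OH) outrank the ring carbons. The three stereocentres are contiguous, 6S,7R,8S: H6 and H7 are cis (cis-fused lactone) and the C8 isovalerate is anti to C11 on C7. Sensitive groups are the α-methylene lactone and the C10 enal (two Michael acceptors), the free allylic C15 alcohol, and the O6/O8 acyl pattern, which can translactonise once O8 is free. The difficulty is closing a ten-membered ring that holds two ring-cis trisubstituted alkenes without scrambling them, while keeping C14/C15 and O6/O8 differentiated. The strategy rests on C2–C3: it is the only ring single bond whose two carbons are both primary and allylic, so an NH can stand in for it in an eleven-membered diallylamine and be excised later.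

**Retrosynthetic reasoning**

31 ⇐ 30. The C14 aldehyde and C15 alcohol are unmasked last from a dimethyl acetal and a silyl ether, so the enal is never exposed to amines or carbanions.

30 ⇐ 29. C11=C13 is cut by a Horner–Wadsworth–Emmons methylenation. Until then the lactone is carried as its C11 phosphonate, which is not a Michael acceptor.

29 ⇐ 26. The C2–C3 bond is replaced by an NH bridge. Forward, the eleven-membered diallylamine 26 must lose its nitrogen as N2 and the two primary allylic termini must join. This exchanges a hard ten-membered C–C closure for an N-alkylation and leaves the stereotriad untouched.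

26 ⇐ 25 ⇐ 24. The N–C2 bond is cut; forward, an intramolecular Mitsunobu N-alkylation of the C3 sulfonamide by the C2 allylic alcohol, then thiolate removal of the sulfonyl group. Closure at C2 and not at C3, and without carbonate base, is chosen because C11–H of the phosphonolactone is acidic: an electrophile at C3 sits six atoms from C11, one at C2 seven.

24 ⇐ 23 ⇐ 21 + 22. The N–C3 bond is made intermolecularly from alcohol 21 and sulfonamide 22, then the C2 ether is cleaved oxidatively.

21 ⇐ 20. C3–C4 is cut to the vinyl iodide 20. The iodide fixes the C4=C5 geometry and keeps that alkene inert during the earlier epoxidation.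

20 ⇐ 19 ⇐ 18 ⇐ 16 + 17. The C8 ester comes off first, then the C7–C11 bond: the C6 phosphonoacetate of a cis-7,8-epoxide opens the epoxide at C7 with inversion. The cis-lactone with O8 anti to C11 requires the threo cis-epoxy alcohol 16.

16 ⇐ 15. The epoxide is put on the Z alkene C7=C8 by a hydroxyl-directed peracid, where A(1,3) strain gives the threo isomer. A titanium–tartrate epoxidation is not used: on a Z secondary allylic alcohol it is slow and favours the erythro isomer.

15 ⇐ 13. The iodoalkene comes from trans-hydroalumination of the propargylic alcohol and iodination; aluminium, and later C3, end up cis to C6.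

13 ⇐ 11 + 12. C5–C6 is cut; forward, an enantioselective alkynylation of the Z enal sets C6, the only stereocentre made by reagent control.

11 ⇐ 10 ⇐ 8 ⇐ 7 ⇐ 5 + 6. C1=C10 is cut by an E-selective Horner–Wadsworth–Emmons reaction (carbonyl trans to C2, which is the ring-cis geometry). The Weinreb amide then gives the C14 aldehyde and its acetal.

5 ⇐ 3 + 4; 3 ⇐ 2 ⇐ 1. C9–C10 is cut by allylic alkylation; the Z C7=C8 alkene is taken over from 1.

**Alternatives that were turned down**

Alternative 1: The disconnection is C7–C8 in an open chain, made by an Ireland–Claisen rearrangement. A chelated glycolate enolate of a C13 allylic ester, trapped as the silyl ketene acetal, rearranges through a chair to A1, the C9 acid with C8 ether, C11=C13 methylene on C7 and C6 silyl ether.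
- For: C7 and C8 are set together with chirality transfer from C6, the reaction class is thoroughly established, and the exocyclic methylene arrives without a phosphonate. On stereocontrol and precedent it is at least as strong as the peracid/epoxide-opening sequence used here.
- Against: A1 is still acyclic. C9 must be homologated into the C10 enal unit, the alkyne converted into the C4=C5 alkene with C3, C12 oxidised and lactonised, the ether at C8 exchanged for the isovalerate, and three kinds of silyl ether told apart. The ten-membered ring is not addressed at all.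
- Comparison: the chosen strategy gives up some stereochemical elegance and accepts an unprecedented step, but it supplies a ring closure and has the lactone and ester in place before the ring is formed.

Alternative 2: The disconnection is C7–C11 and C11=C13 in a preformed ten-membered ring. The C6 phosphonoacetate carbanion of a ring cis-7,8-epoxide opens C7, and in-flask methylenation gives A2, the α-methylene cis-lactone with free C8 hydroxyl.
- For: lactone, C7 configuration, C8 oxygen and methylene come in one flask, and the end-game is very short. The lactone tactic is the same as in the chosen route, so on that chemistry the two are equal.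
- Against: it presupposes the cyclodecadiene with a face-defined epoxide, so the medium-ring closure is only moved upstream. Ring epoxides of this type are prone to transannular cyclisation, the backside trajectory at C7 is conformation-dependent in the ring, and a C8 alkoxide beside a fresh α-methylene lactone invites translactonisation and oxa-Michael addition.
- Comparison: the chosen route runs the same opening on an open chain, where A(1,3) strain controls the epoxide, and forms the carbocycle afterwards without carbanions.

Alternative 3: The disconnection is C1=C10. An α-formyl phosphorane centre at C10 condenses with a C1 aldehyde of the same chain to give A3, the ten-membered enal.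
- For: ring, alkene and C14 oxidation state are made at once, the preferred enal geometry is the ring-cis one, and macrocyclic Wittig reactions are known. On directness and precedent it is stronger than nitrogen deletion.
- Against: a formyl-stabilised ylide is a poor nucleophile for a strained ten-membered closure (dimers, forcing conditions), and an enolisable C1 aldehyde must survive ylide generation. A3 still lacks the lactone, so C12 must be oxidised selectively and three silyl ethers differentiated afterwards.
- Comparison: the chosen strategy closes an eleven-membered ring by N-alkylation with the lactone already built, at the price of one step outside known chemistry.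

Key step: step 19

Remark: locants C1–C15 and the descriptors attached to them follow the germacrane numbering of 31; in open-chain intermediates the descriptors change with substituent priorities while the spatial arrangement stays the same.
Remark: the (S,S) antipode of ProPhenol is assumed to deliver the alkynyl group to the Si face of 11; if the sense is the reverse, the (R,R) ligand is used.
Remark: compounds 4, 6, 12, 17 and 22, (tributylstannyl)methanol and the anomeric amide reagent are taken as commercial.

Step 1
Reactants: 1 cis-2-butene-1,4-diol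
Product: 2 (Z)-4-(tert-butyldimethylsilyloxy)but-2-en-1-ol
Conditions: NaH (1.0 equiv), THF, 0 °C; TBSCl (1.0 equiv), 0 °C → rt
Reagents that add atoms: tert-butyldimethylsilyl chloride, C[Si](C)(Cl)C(C)(C)C
Why: Monosilylation of a symmetrical diol through its monosodium alkoxide; the cis geometry of the future C7=C8 bond is carried in from 1.

Step 2
Reactants: 2 (Z)-4-(tert-butyldimethylsilyloxy)but-2-en-1-ol
Product: 3 (Z)-4-bromo-1-(tert-butyldimethylsilyloxy)but-2-ene
Conditions: CBr4, PPh3, CH2Cl2, −20 → 0 °C
Reagents that add atoms: tetrabromomethane, BrC(Br)(Br)Br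
Why: Appel bromination of a primary allylic alcohol under neutral conditions, which keeps the Z alkene and the silyl ether.

Step 3
Reactants: 3 (Z)-4-bromo-1-(tert-butyldimethylsilyloxy)but-2-ene; 4 diethyl [2-(methoxy(methyl)amino)-2-oxoethyl]phosphonate
Product: 5 diethyl [(Z)-6-(tert-butyldimethylsilyloxy)-1-(methoxy(methyl)amino)-1-oxohex-4-en-2-yl]phosphonate (racemic)
Conditions: 4 (1.5 equiv), NaH, THF/DMF, 0 °C; then 3, 0 °C → rt
Reagents that add atoms: none
Why: SN2 alkylation of the phosphonate-stabilised amide enolate at the primary allylic bromide forms C9–C10; excess 4 suppresses dialkylation.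

Step 4
Reactants: 5 diethyl [(Z)-6-(tert-butyldimethylsilyloxy)-1-(methoxy(methyl)amino)-1-oxohex-4-en-2-yl]phosphonate; 6 (4-methoxybenzyloxy)acetaldehyde
Product: 7 (2E)-2-[(Z)-4-(tert-butyldimethylsilyloxy)but-2-enyl]-N-methoxy-4-(4-methoxybenzyloxy)-N-methylbut-2-enamide
Conditions: NaH (0.95 equiv), THF, 0 °C; then 6, 0 °C → rt
Reagents that add atoms: none
Why: Horner–Wadsworth–Emmons olefination of an α-substituted phosphonoamide puts the carbonyl trans to the aldehyde-derived carbon, i.e. C2 cis to C9, the ring-cis C1=C10 geometry; a slight deficit of base avoids deconjugation of the skipped diene.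

Step 5
Reactants: 7 (2E)-2-[(Z)-4-(tert-butyldimethylsilyloxy)but-2-enyl]-N-methoxy-4-(4-methoxybenzyloxy)-N-methylbut-2-enamide
Product: 8 (2E)-2-[(Z)-4-(tert-butyldimethylsilyloxy)but-2-enyl]-4-(4-methoxybenzyloxy)but-2-enal
Conditions: iBu2AlH (1.3 equiv), THF, −78 °C; aq. Rochelle salt
Reagents that add atoms: none
Why: Weinreb amide reduction stops at the chelated aluminium hemiaminal and releases the enal (C14) on work-up, without over-reduction or change of geometry.

Step 6
Reactants: 8 (2E)-2-[(Z)-4-(tert-butyldimethylsilyloxy)but-2-enyl]-4-(4-methoxybenzyloxy)but-2-enal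
Product: 10 (2Z,5E)-5-(dimethoxymethyl)-7-(4-methoxybenzyloxy)hepta-2,5-dien-1-ol, via silyl ether acetal 9 (not isolated)
Conditions: HC(OMe)3, camphorsulfonic acid (5 mol %), MeOH, 0 °C → rt; Et3N quench
Reagents that add atoms: trimethyl orthoformate, COC(OC)OC; methanol, CO
Why: Acid-catalysed acetalisation with orthoformate as water scavenger is followed in the same medium by methanolysis of the primary allylic silyl ether; the PMB ether is inert and methanol as solvent holds C14 as the dimethyl acetal.

Step 7
Reactants: 10 (2Z,5E)-5-(dimethoxymethyl)-7-(4-methoxybenzyloxy)hepta-2,5-dien-1-ol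
Product: 11 (2Z,5E)-5-(dimethoxymethyl)-7-(4-methoxybenzyloxy)hepta-2,5-dienal
Conditions: Dess–Martin periodinane, NaHCO3, CH2Cl2, 0 °C; crude aldehyde used at once
Reagents that add atoms: none
Why: Buffered, non-basic Dess–Martin oxidation of the Z allylic alcohol gives the Z enal (C6) without isomerisation or loss of the acetal.

Step 8
Reactants: 11 (2Z,5E)-5-(dimethoxymethyl)-7-(4-methoxybenzyloxy)hepta-2,5-dienal; 12 tert-butyldimethyl(prop-2-yn-1-yloxy)silane
Product: 13 (4R,5Z,8E)-1-(tert-butyldimethylsilyloxy)-8-(dimethoxymethyl)-10-(4-methoxybenzyloxy)deca-5,8-dien-2-yn-4-ol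
Conditions: 12 (3 equiv), Me2Zn (3 equiv), (S,S)-ProPhenol (20 mol %), Ph3PO (40 mol %), toluene, 0 °C; then 11, 4 °C
Reagents that add atoms: none
Why: Zinc–ProPhenol-catalysed enantioselective alkynylation of an α,β-unsaturated aldehyde; the dinuclear zinc complex binds aldehyde and alkynylzinc and delivers the alkyne to the Si face, forming C5–C6 and setting C6 (R).

Step 9
Reactants: 13 (4R,5Z,8E)-1-(tert-butyldimethylsilyloxy)-8-(dimethoxymethyl)-10-(4-methoxybenzyloxy)deca-5,8-dien-2-yn-4-ol
Product: 15 (2Z,4R,5Z,8E)-1-(tert-butyldimethylsilyloxy)-8-(dimethoxymethyl)-2-iodo-10-(4-methoxybenzyloxy)deca-2,5,8-trien-4-ol, via cyclic alkenylalanate 14 (not isolated)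
Conditions: NaAlH2(OCH2CH2OMe)2 (Red-Al, 2.0 equiv), THF, 0 °C → rt; EtOAc; I2, −78 → 0 °C
Reagents that add atoms: iodine, II
Why: Hydroxyl-directed trans-hydroalumination of the propargylic alcohol puts aluminium on the distal carbon C4 in a five-membered alkoxyalanate and hydrogen on C5; iodinolysis with retention gives the Z iodoalkene, so that the carbon later attached to C4 is cis to C6.

Step 10
Reactants: 15 (2Z,4R,5Z,8E)-1-(tert-butyldimethylsilyloxy)-8-(dimethoxymethyl)-2-iodo-10-(4-methoxybenzyloxy)deca-2,5,8-trien-4-ol
Product: 16 (6S,7R,8S)-7,8-epoxide of 15 (threo cis-epoxy alcohol)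
Conditions: mCPBA (1.2 equiv), NaHCO3, CH2Cl2, 0 °C
Reagents that add atoms: 3-chloroperoxybenzoic acid, OOC(=O)c1cccc(Cl)c1
Why: Hydroxyl-directed peracid epoxidation; A(1,3) strain with the cis C9 substituent holds H6 in the alkene plane, so the peracid hydrogen-bonded to O6 attacks the face that gives the threo epoxy alcohol and sets C7 and C8. The iodoalkene and the C1=C10 alkene, which carries an allylic acetal and an allylic ether, are too electron-poor to compete.

Step 11
Reactants: 16 (6S,7R,8S)-7,8-epoxide of 15; 17 diethylphosphonoacetic acid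
Product: 18 C6 diethylphosphonoacetate of 16 (6S,7S,8S)
Conditions: 17 (1.5 equiv), DCC, DMAP (10 mol %), CH2Cl2, 0 °C → rt
Reagents that add atoms: none
Why: Steglich esterification of the secondary alcohol; neutral conditions leave epoxide, acetal and vinyl iodide untouched.

Step 12
Reactants: 18 C6 diethylphosphonoacetate of 16
Product: 19 hydroxy phosphonolactone (6R,7R,8S): cis-6,12-lactone with diethoxyphosphoryl on C11 (either epimer) and free C8 hydroxyl
Conditions: NaN(SiMe3)2 (1.05 equiv), THF, −78 °C → rt; AcOH, 0 °C
Reagents that add atoms: none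
Why: Intramolecular 5-exo-tet epoxide opening by the tethered phosphonate-stabilised ester enolate, the tethered form of the phosphonoacetate–epoxide lactone annulation; backside attack inverts C7, leaves C8 unchanged and closes the cis-lactone. The C8 alkoxide is quenched by proton transfer from C11–H, and the resulting enolate resists translactonisation until the cold acidic quench.

Step 13
Reactants: 19 hydroxy phosphonolactone (6R,7R,8S)
Product: 20 C8 isovalerate of 19 (6R,7R,8S)
Conditions: (iPrCH2CO)2O (1.5 equiv), pyridine, DMAP (cat.), CH2Cl2, 0 °C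
Reagents that add atoms: 3-methylbutanoic anhydride, CC(C)CC(=O)OC(=O)CC(C)C
Why: DMAP-catalysed acylation of the secondary alcohol under conditions too weakly basic to form the C11 carbanion; it fixes O8 and closes off translactonisation.

Step 14
Reactants: 20 C8 isovalerate of 19
Product: 21 C3 alcohol (6S,7R,8S): 20 with CH2OH in place of iodine (4E)
Conditions: Bu3SnCH2OH (2 equiv), Pd(PPh3)4 (10 mol %), 1,4-dioxane, 85 °C
Reagents that add atoms: (tributylstannyl)methanol, CCCC[Sn](CCCC)(CCCC)CO
Why: Stille hydroxymethylation of a vinyl iodide with retention of alkene geometry installs C3 cis to C6 under neutral conditions that leave the acidic C11–H and the esters alone.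

Step 15
Reactants: 21 C3 alcohol (6S,7R,8S); 22 2-nitrobenzenesulfonamide
Product: 23 C3 2-nitrobenzenesulfonamide (6S,7R,8S)
Conditions: 22 (3 equiv), PPh3, DIAD, THF, 0 °C → rt
Reagents that add atoms: none
Why: Mitsunobu N-alkylation of the acidic sulfonamide by the primary allylic alcohol (SN2 at C3); excess 22 limits dialkylation, and carbon acids of the phosphonoacetate class are poor Mitsunobu partners, so C11 is not alkylated.

Step 16
Reactants: 23 C3 2-nitrobenzenesulfonamide (6S,7R,8S)
Product: 24 C2 alcohol (6S,7R,8S): 23 without the 4-methoxybenzyl group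
Conditions: DDQ (1.3 equiv), CH2Cl2/pH 7 phosphate buffer (10:1), 0 °C
Reagents that add atoms: none
Why: Oxidative cleavage of the PMB ether; the buffer protects the allylic acetal and the silyl ether.

Step 17
Reactants: 24 C2 alcohol (6S,7R,8S)
Product: 25 N-(2-nitrobenzenesulfonyl) eleven-membered aza-macrocycle (6S,7R,8S)
Conditions: PPh3 (3 equiv), DIAD (3 equiv), toluene/THF, 0.002 M, syringe-pump addition of 24, rt
Reagents that add atoms: none
Why: Intramolecular Fukuyama–Mitsunobu N-alkylation (exo-tet SN2 at the unhindered C2) closes the eleven-membered ring; the cis-lactone acts as a turn that brings the two cis-alkenyl arms together, and the absence of carbonate base keeps C11 out of the reaction.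

Step 18
Reactants: 25 N-(2-nitrobenzenesulfonyl) eleven-membered aza-macrocycle
Product: 26 eleven-membered cyclic diallylamine (6S,7R,8S) with NH between C2 and C3
Conditions: PhSH (3 equiv), K2CO3 (3 equiv), MeCN, rt; used directly
Reagents that add atoms: none
Why: Fukuyama denosylation: thiolate adds ipso to the nitroarene, SO2 is lost and the secondary amine is released; esters, acetal and silyl ether survive, and the amine is taken on at once to limit acyl transfer to nitrogen.

Step 19
Reactants: 26 eleven-membered cyclic diallylamine (6S,7R,8S)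
Product: 29 ten-membered phosphonolactone (6S,7R,8S; 1(10)E,4E) with C8 isovalerate, C14 dimethyl acetal and C15 silyl ether, via N-benzyloxy hydrazide 27 (not isolated), via isodiazene 28 (not isolated)
Conditions: N-(benzyloxy)-N-(pivaloyloxy)-4-(trifluoromethyl)benzamide (1.5 equiv), THF (0.05 M), 45 °C
Reagents that add atoms: none
Why: Proposed new method: the ring nitrogen of 26 attacks the electrophilic amide nitrogen with loss of pivalate to give hydrazide 27, which expels benzyl 4-(trifluoromethyl)benzoate to leave isodiazene 28; loss of N2 from 28, directly or after a [2,3] shift to the cyclic 1,2-diazene, gives a tethered singlet pair of allyl radicals spanning C2–C1–C10 and C3–C4–C5 that collapses to the C2–C3 bond. The closest known reaction type is nitrogen deletion of secondary amines by anomeric amides, established for benzylic and cyclic amines but not for a medium-ring diallylamine. The ten-membered ring is closed by radical–radical recombination as a contraction of the eleven-membered ring, so the entropic cost of bringing the ends together was already paid in step 17. No stereocentre is formed, and C6, C7 and C8 lie at least three bonds from the reacting carbons. The step needs coupling at the two primary termini and retention of both ring-cis double bonds: bonding at C10 (fully substituted, next to the acetal) or at C5 (next to the lactone carbinol) would give congested six- or eight-membered rings, and the short tether together with the rotational barrier of allyl radicals holds both fragments in their ring-cis form for the lifetime of the pair. The amine cannot add to a Michael acceptor because C11 carries the phosphonate and C14 is an acetal, and neither esters nor silyl ether react with the reagent.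

Step 20
Reactants: 29 ten-membered phosphonolactone (6S,7R,8S)
Product: 30 α-methylene lactone (6S,7R,8S) with C14 dimethyl acetal and C15 silyl ether
Conditions: 37% aq. HCHO (excess), K2CO3 (2 equiv), THF, 0 °C → rt
Reagents that add atoms: formaldehyde, C=O
Why: Horner–Wadsworth–Emmons methylenation of the α-phosphono lactone under carbonate; both C11 epimers converge on the C11=C13 alkene, and the acetal and isovalerate tolerate the mild base.

Step 21
Reactants: 30 α-methylene lactone (6S,7R,8S)
Product: 31 (6S,7R,8S,1(10)E,4E)-15-hydroxy-8-(3-methylbutanoyloxy)-14-oxogermacra-1(10),4,11(13)-trien-12,6-olide (CNP0345200.9)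
Conditions: AcOH/THF/H2O (3:1:1), rt
Reagents that add atoms: water, O
Why: Dilute aqueous acid hydrolyses the allylic dimethyl acetal to the C14 enal and cleaves the primary allylic silyl ether at C15; the methylene lactone, the ester and the stereocentres are stable to these conditions.

**Compound list**

1 | cis-2-butene-1,4-diol | OC/C=C\CO | starting material
2 | (Z)-4-(tert-butyldimethylsilyloxy)but-2-en-1-ol | OC/C=C\CO[Si](C)(C)C(C)(C)C | intermediate
3 | (Z)-4-bromo-1-(tert-butyldimethylsilyloxy)but-2-ene | BrC/C=C\CO[Si](C)(C)C(C)(C)C | intermediate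
4 | diethyl [2-(methoxy(methyl)amino)-2-oxoethyl]phosphonate | CCOP(=O)(OCC)CC(=O)N(C)OC | starting material
5 | diethyl [(Z)-6-(tert-butyldimethylsilyloxy)-1-(methoxy(methyl)amino)-1-oxohex-4-en-2-yl]phosphonate, racemic | CCOP(=O)(OCC)C(C/C=C\CO[Si](C)(C)C(C)(C)C)C(=O)N(C)OC | intermediate
6 | (4-methoxybenzyloxy)acetaldehyde | O=CCOCc1ccc(OC)cc1 | starting material
7 | (2E)-2-[(Z)-4-(tert-butyldimethylsilyloxy)but-2-enyl]-N-methoxy-4-(4-methoxybenzyloxy)-N-methylbut-2-enamide | CON(C)C(=O)/C(C/C=C\CO[Si](C)(C)C(C)(C)C)=C/COCc1ccc(OC)cc1 | intermediate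
8 | (2E)-2-[(Z)-4-(tert-butyldimethylsilyloxy)but-2-enyl]-4-(4-methoxybenzyloxy)but-2-enal | O=C/C(C/C=C\CO[Si](C)(C)C(C)(C)C)=C/COCc1ccc(OC)cc1 | intermediate
9 | dimethyl acetal of 8 with the silyl ether still in place | COC(OC)/C(C/C=C\CO[Si](C)(C)C(C)(C)C)=C/COCc1ccc(OC)cc1 | intermediate
10 | (2Z,5E)-5-(dimethoxymethyl)-7-(4-methoxybenzyloxy)hepta-2,5-dien-1-ol | COC(OC)/C(C/C=C\CO)=C/COCc1ccc(OC)cc1 | intermediate
11 | (2Z,5E)-5-(dimethoxymethyl)-7-(4-methoxybenzyloxy)hepta-2,5-dienal | COC(OC)/C(C/C=C\C=O)=C/COCc1ccc(OC)cc1 | intermediate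
12 | tert-butyldimethyl(prop-2-yn-1-yloxy)silane | C#CCO[Si](C)(C)C(C)(C)C | starting material
13 | (4R,5Z,8E)-1-(tert-butyldimethylsilyloxy)-8-(dimethoxymethyl)-10-(4-methoxybenzyloxy)deca-5,8-dien-2-yn-4-ol (C6 R) | CC(C)(C)[Si](C)(C)OCC#C[C@H](O)/C=C\C/C(=C\COCc1ccc(OC)cc1)C(OC)OC | intermediate
14 | sodium cyclic alkenylalanate from 13 (Al on C4 and O6, two 2-methoxyethoxy ligands) | [Na+].COCCO[Al-]1(OCCOC)O[C@H](/C=C\C/C(=C\COCc2ccc(OC)cc2)C(OC)OC)C=C1CO[Si](C)(C)C(C)(C)C | intermediate
15 | (2Z,4R,5Z,8E)-1-(tert-butyldimethylsilyloxy)-8-(dimethoxymethyl)-2-iodo-10-(4-methoxybenzyloxy)deca-2,5,8-trien-4-ol (C6 R) | CC(C)(C)[Si](C)(C)OC/C(I)=C/[C@H](O)/C=C\C/C(=C\COCc1ccc(OC)cc1)C(OC)OC | intermediate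
16 | (6S,7R,8S)-7,8-epoxide of 15, threo cis-epoxy alcohol | CC(C)(C)[Si](C)(C)OC/C(I)=C/[C@H](O)[C@H]1O[C@H]1C/C(=C\COCc1ccc(OC)cc1)C(OC)OC | intermediate
17 | diethylphosphonoacetic acid | OC(=O)CP(=O)(OCC)OCC | starting material
18 | C6 diethylphosphonoacetate of 16 (6S,7S,8S) | CCOP(=O)(OCC)CC(=O)O[C@@H](/C=C(/CO[Si](C)(C)C(C)(C)C)I)[C@H]1O[C@H]1C/C(=C\COCc1ccc(OC)cc1)C(OC)OC | intermediate
19 | hydroxy phosphonolactone (6R,7R,8S): cis-6,12-lactone, C11 diethoxyphosphoryl (either epimer), free C8 OH, (4Z)-C4 iodide, C15 silyl ether, C2 PMB ether, C14 dimethyl acetal | CCOP(=O)(OCC)C1C(=O)O[C@@H](/C=C(/CO[Si](C)(C)C(C)(C)C)I)[C@H]1[C@@H](O)C/C(=C\COCc1ccc(OC)cc1)C(OC)OC | intermediate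
20 | C8 isovalerate of 19 (6R,7R,8S) | CCOP(=O)(OCC)C1C(=O)O[C@@H](/C=C(/CO[Si](C)(C)C(C)(C)C)I)[C@H]1[C@@H](OC(=O)CC(C)C)C/C(=C\COCc1ccc(OC)cc1)C(OC)OC | intermediate
21 | C3 alcohol (6S,7R,8S; 4E): 20 with CH2OH in place of iodine | CCOP(=O)(OCC)C1C(=O)O[C@@H](/C=C(/CO[Si](C)(C)C(C)(C)C)CO)[C@H]1[C@@H](OC(=O)CC(C)C)C/C(=C\COCc1ccc(OC)cc1)C(OC)OC | intermediate
22 | 2-nitrobenzenesulfonamide | NS(=O)(=O)c1ccccc1[N+](=O)[O-] | starting material
23 | C3 2-nitrobenzenesulfonamide (6S,7R,8S) | CCOP(=O)(OCC)C1C(=O)O[C@@H](/C=C(/CO[Si](C)(C)C(C)(C)C)CNS(=O)(=O)c2ccccc2[N+](=O)[O-])[C@H]1[C@@H](OC(=O)CC(C)C)C/C(=C\COCc1ccc(OC)cc1)C(OC)OC | intermediate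
24 | C2 alcohol (6S,7R,8S): 23 without the PMB group | CCOP(=O)(OCC)C1C(=O)O[C@@H](/C=C(/CO[Si](C)(C)C(C)(C)C)CNS(=O)(=O)c2ccccc2[N+](=O)[O-])[C@H]1[C@@H](OC(=O)CC(C)C)C/C(=C\CO)C(OC)OC | intermediate
25 | N-(2-nitrobenzenesulfonyl) eleven-membered aza-macrocycle (6S,7R,8S), N between C2 and C3 | CCOP(=O)(OCC)C1C(=O)O[C@H]2/C=C(/CO[Si](C)(C)C(C)(C)C)CN(S(=O)(=O)c3ccccc3[N+](=O)[O-])C/C=C(/C(OC)OC)C[C@H](OC(=O)CC(C)C)[C@@H]12 | intermediate
26 | eleven-membered cyclic diallylamine (6S,7R,8S), NH between C2 and C3 | CCOP(=O)(OCC)C1C(=O)O[C@H]2/C=C(/CO[Si](C)(C)C(C)(C)C)CNC/C=C(/C(OC)OC)C[C@H](OC(=O)CC(C)C)[C@@H]12 | intermediate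
27 | N-benzyloxy-N-[4-(trifluoromethyl)benzoyl] hydrazide of 26 | CCOP(=O)(OCC)C1C(=O)O[C@H]2/C=C(/CO[Si](C)(C)C(C)(C)C)CN(N(OCc3ccccc3)C(=O)c3ccc(cc3)C(F)(F)F)C/C=C(/C(OC)OC)C[C@H](OC(=O)CC(C)C)[C@@H]12 | intermediate
28 | isodiazene (1,1-diazene) of 26 | CCOP(=O)(OCC)C1C(=O)O[C@H]2/C=C(/CO[Si](C)(C)C(C)(C)C)C[N+](=[N-])C/C=C(/C(OC)OC)C[C@H](OC(=O)CC(C)C)[C@@H]12 | intermediate
29 | ten-membered phosphonolactone (6S,7R,8S; 1(10)E,4E), C8 isovalerate, C14 dimethyl acetal, C15 silyl ether | CCOP(=O)(OCC)C1C(=O)O[C@H]2/C=C(/CO[Si](C)(C)C(C)(C)C)CC/C=C(/C(OC)OC)C[C@H](OC(=O)CC(C)C)[C@@H]12 | intermediate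
30 | α-methylene lactone (6S,7R,8S) with C14 dimethyl acetal and C15 silyl ether | C=C1C(=O)O[C@H]2/C=C(/CO[Si](C)(C)C(C)(C)C)CC/C=C(/C(OC)OC)C[C@H](OC(=O)CC(C)C)[C@@H]12 | intermediate
31 | (6S,7R,8S,1(10)E,4E)-15-hydroxy-8-(3-methylbutanoyloxy)-14-oxogermacra-1(10),4,11(13)-trien-12,6-olide | C=C1C(=O)O[C@H]2/C=C(/CO)CC/C=C(/C=O)C[C@H](OC(=O)CC(C)C)[C@@H]12 | target

**Step count and least certain steps**

Total step count: 21. Longest linear sequence: 21 steps, from 1 to 31.

Step 19 (key step, proposed new method). Most likely to go wrong: loss of regiocontrol in the recombination. If the isodiazene first undergoes a [2,3] shift, nitrogen leaves from C10 or C5 and the radical pair may collapse there, giving vinyl-substituted eight-membered rings. Rotation within an allyl radical before coupling would scramble a ring-cis alkene, and disproportionation to dienes or slow amination of the hindered ring amine are also possible. Fallback by known chemistry, from 21 back to 29: the PMB ether of 21 is cleaved with buffered DDQ to the C2,C3-diol F1; CBr4/PPh3 with 2,6-lutidine converts it into the bis(allylic bromide) F2; F2 is added slowly to Ni(CO)4 in N-methylpyrrolidone at 50 °C. This nickel-carbonyl-mediated reductive coupling of bis(allylic bromides) to cyclic 1,5-dienes joins the two primary termini to give 29 under neutral conditions, so C11–H is not deprotonated. Its known weakness is equilibration of the allylnickel geometry, against which the medium ring favours the ring-cis form.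

Step 17. Most likely to go wrong: intermolecular N-alkylation to dimers and oligomers because of medium-ring strain, or deprotonation of C11–H by the sulfonamide anion followed by seven-membered C-alkylation at the activated C2. Fallback from 21 back to 26, changing the nitrogen carrier to a more acidic one whose anion cannot deprotonate C11 and whose removal needs no carbonate: Mitsunobu reaction of 21 with 2,4-dinitrobenzenesulfonamide gives the C3 dinitrobenzenesulfonamide F3; buffered DDQ frees the C2 alcohol F4; high-dilution Mitsunobu closure gives the N-(2,4-dinitrobenzenesulfonyl) macrocycle F5; thioglycolic acid and Et3N at rt release 26.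

Step 14. Most likely to go wrong: slow transfer of the sp3 hydroxymethyl group from tin, so that protodeiodination or homocoupling takes over, or ionisation of the allylic C6–O lactone bond by zerovalent palladium at 85 °C. Fallback from 20 back to 21: reductive carbonylation of the vinyl iodide (CO 1 atm, Bu3SnH added slowly, Pd(PPh3)4, THF, 50 °C) gives the C3 enal F6, which is reduced at once under Luche conditions (NaBH4, CeCl3·7H2O, MeOH, −40 °C) to 21. The immediate reduction forestalls isomerisation of the less stable enal geometry and elimination of the γ-acyloxy group.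

Step 8. Most likely to go wrong: Z to E isomerisation of the enal, or conjugation of its skipped diene, under the zinc alkoxide/amine conditions before addition, with loss of the C7=C8 geometry and of enantiomeric purity. Fallback from 11 and 12 back to 13: the lithium acetylide of 12 (nBuLi, THF, −78 °C) adds to 11 to give the racemic alcohol F7; MnO2 oxidises it to the ynone F8; Corey–Bakshi–Shibata reduction at −78 °C with catecholborane and the (R)-methyl oxazaborolidine gives 13. The (R) catalyst is chosen on the assumption that the Z alkenyl group acts as the large and the alkynyl group as the small substituent.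

**Further compounds**

F1 | step 19 | C2,C3-diol: 21 without the PMB group | CCOP(=O)(OCC)C1C(=O)O[C@@H](/C=C(/CO[Si](C)(C)C(C)(C)C)CO)[C@H]1[C@@H](OC(=O)CC(C)C)C/C(=C\CO)C(OC)OC
F2 | step 19 | C2,C3-bis(allylic bromide) | CCOP(=O)(OCC)C1C(=O)O[C@@H](/C=C(/CO[Si](C)(C)C(C)(C)C)CBr)[C@H]1[C@@H](OC(=O)CC(C)C)C/C(=C\CBr)C(OC)OC
F3 | step 17 | C3 2,4-dinitrobenzenesulfonamide with C2 PMB ether | CCOP(=O)(OCC)C1C(=O)O[C@@H](/C=C(/CO[Si](C)(C)C(C)(C)C)CNS(=O)(=O)c2ccc(cc2[N+](=O)[O-])[N+](=O)[O-])[C@H]1[C@@H](OC(=O)CC(C)C)C/C(=C\COCc1ccc(OC)cc1)C(OC)OC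
F4 | step 17 | C3 2,4-dinitrobenzenesulfonamide with free C2 alcohol | CCOP(=O)(OCC)C1C(=O)O[C@@H](/C=C(/CO[Si](C)(C)C(C)(C)C)CNS(=O)(=O)c2ccc(cc2[N+](=O)[O-])[N+](=O)[O-])[C@H]1[C@@H](OC(=O)CC(C)C)C/C(=C\CO)C(OC)OC
F5 | step 17 | N-(2,4-dinitrobenzenesulfonyl) eleven-membered aza-macrocycle | CCOP(=O)(OCC)C1C(=O)O[C@H]2/C=C(/CO[Si](C)(C)C(C)(C)C)CN(S(=O)(=O)c3ccc(cc3[N+](=O)[O-])[N+](=O)[O-])C/C=C(/C(OC)OC)C[C@H](OC(=O)CC(C)C)[C@@H]12
F6 | step 14 | C3 enal: 20 with CHO in place of iodine | CCOP(=O)(OCC)C1C(=O)O[C@@H](/C=C(/CO[Si](C)(C)C(C)(C)C)C=O)[C@H]1[C@@H](OC(=O)CC(C)C)C/C(=C\COCc1ccc(OC)cc1)C(OC)OC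
F7 | step 8 | racemic 13 | CC(C)(C)[Si](C)(C)OCC#CC(O)/C=C\C/C(=C\COCc1ccc(OC)cc1)C(OC)OC
F8 | step 8 | C6 ynone: (5Z,8E)-1-(tert-butyldimethylsilyloxy)-8-(dimethoxymethyl)-10-(4-methoxybenzyloxy)deca-5,8-dien-2-yn-4-one | CC(C)(C)[Si](C)(C)OCC#CC(=O)/C=C\C/C(=C\COCc1ccc(OC)cc1)C(OC)OC
A1 | alternative 1 | C9 carboxylic acid with C8 4-methoxybenzyl ether, C11=C13 methylene unit (C12 triethylsilyl ether) on C7, C6 triethylsilyl ether, C4≡C5 alkyne and C15 tert-butyldiphenylsilyl ether | OC(=O)[C@H](OCc1ccc(OC)cc1)[C@@H](C(=C)CO[Si](CC)(CC)CC)[C@@H](O[Si](CC)(CC)CC)C#CCO[Si](c1ccccc1)(c1ccccc1)C(C)(C)C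
A2 | alternative 2 | ten-membered α-methylene cis-6,12-lactone with free C8 hydroxyl, C14 dimethyl acetal and C15 tert-butyldimethylsilyl ether | C=C1C(=O)O[C@H]2/C=C(/CO[Si](C)(C)C(C)(C)C)CC/C=C(/C(OC)OC)C[C@H](O)[C@@H]12
A3 | alternative 3 | ten-membered C14 enal with C8 isovalerate, C6 and C12 triethylsilyl ethers, C15 tert-butyldiphenylsilyl ether and C11=C13 methylene | C=C(CO[Si](CC)(CC)CC)[C@H]1[C@@H](O[Si](CC)(CC)CC)/C=C(/CO[Si](c2ccccc2)(c2ccccc2)C(C)(C)C)CC/C=C(/C=O)C[C@@H]1OC(=O)CC(C)C
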